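**Plan**

Locants follow the target: carbocycle C1–C14; C1 bears the acrylate C15(=C17H2)–C16O2Me; C4 carries Me and OH; C5 is the ketone; C8(Me)=C9 is the E olefin; C12–C13 is the oxirane.
The enabling feature is the γ,δ-unsaturated ketone C5(=O)–C6–C7–C8(Me)=C9 inside the 14-membered ring: cutting C6–C7 and re-joining the C5 oxygen to C9 contracts it to a 12-membered 2-methylene oxacycle (O, C5, C4…C1, C14…C9).
Further cuts: C5=C6 (lactone methylenation), the O–C5 acyl bond (lactonisation), C8–C9 (isopropenyl addition), C3–C4 (lactate enolate alkylation), C2=C3 (methylenation), C10–C11 (amide enolate alkylation) and the C11–C2 bond of the carvone ring (ketol cleavage).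
Forward: the carvone ring is epoxidised and opened to the C11–C2 chain; the chain grows at C11 (C10, C9) and at C2 (C3, then C4/C5); C7/C8 are added; the 12-membered lactone is closed, methylenated and expanded to the 14-membered ring; last, C16 is raised to the methyl ester.
Stereochemistry: C1 from (R)-carvone; C12/C13 from the trans-selective nucleophilic epoxidation it directs; C4 from (R)-lactic acid by self-regeneration of the stereocentre; E-C8=C9 from the chair transition state; C9 is transient.

Key step: step 20

Remark: the C9 carbinol is formed and carried as a mixture of epimers (C9 drawn without configuration in 25–28), because C9 becomes sp2 in step 20.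

**Route**

Step 1
Reactants: 1 (R)-carvone
Product: 2 (R)-10-chlorocarvone
Conditions: Ca(OCl)2, CO2 (dry ice), CH2Cl2/H2O, 0 °C
Reagents that add atoms: calcium hypochlorite, [Ca+2].[O-]Cl.[O-]Cl
Why: Ene-type allylic chlorination by HOCl (released from Ca(OCl)2 and CO2) attacks only the electron-rich isopropenyl group and gives the 2-substituted allyl chloride, while the electron-poor enone olefin and C1 are untouched.

Step 2
Reactants: 2 (R)-10-chlorocarvone
Product: 4 (R)-10-hydroxycarvone, via (R)-10-acetoxycarvone 3 (not isolated)
Conditions: KOAc, Bu4NI (cat.), DMF, 50 °C; then K2CO3, MeOH, rt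
Reagents that add atoms: potassium acetate, CC(=O)[O-].[K+]
Why: SN2 displacement of the primary allylic chloride by acetate, followed by base-catalysed methanolysis of the acetate in the same flask, gives the allylic alcohol under conditions too mild to isomerise the enone.

Step 3
Reactants: 4 (R)-10-hydroxycarvone
Product: 5 (R)-10-(tert-butyldimethylsilyloxy)carvone
Conditions: TBSCl, imidazole, DMF, rt
Reagents that add atoms: tert-butyldimethylsilyl chloride, CC(C)(C)[Si](C)(C)Cl
Why: Standard silylation of the primary allylic alcohol gives an ether that should survive every base, hydride and organometallic step up to the final fluoride treatment.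

Step 4
Reactants: 5 (R)-10-(tert-butyldimethylsilyloxy)carvone
Product: 6 (1R,4R,6R)-epoxy ketone (TBS-oxy trans-carvone oxide; C11 ketone, C12–C13 oxirane)
Conditions: 30% H2O2, NaOH (aq.), MeOH, 0 °C
Reagents that add atoms: hydrogen peroxide, OO
Why: Weitz–Scheffer nucleophilic epoxidation: hydroperoxide adds to the enone anti to the C1 side chain and ring closure gives the oxirane trans to it, which sets C12 and C13, while the isolated olefin and the silyl ether do not react.

Step 5
Reactants: 6 (1R,4R,6R)-epoxy ketone
Product: 8 C2-hydroxy ketone (C2 epimers), via potassium enolate 7 (not isolated)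
Conditions: KN(SiMe3)2, THF, −78 °C; then (±)-trans-2-(phenylsulfonyl)-3-phenyloxaziridine, −78 °C; AcOH quench
Reagents that add atoms: 2-(phenylsulfonyl)-3-phenyloxaziridine, O=S(=O)(c1ccccc1)N1OC1c1ccccc1
Why: Only C2 can be enolised (C12 is fully substituted), so a single enolate forms and is hydroxylated by the N-sulfonyloxaziridine (Davis enolate oxidation); the new carbinol configuration is irrelevant because C2 is cut from C11 in the next step.

Step 6
Reactants: 8 C2-hydroxy ketone
Product: 9 seco ester aldehyde (C11 methyl ester on the oxirane; C2 aldehyde)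
Conditions: Pb(OAc)4, MeOH/PhMe (1:1), 0 °C
Reagents that add atoms: methanol, CO
Why: Criegee-type cleavage of the α-ketol through its methanol hemiketal breaks C11–C2 and delivers C11 as the methyl ester and C2 as the aldehyde, without touching the oxirane, the olefin or C1.

Step 7
Reactants: 9 seco ester aldehyde
Product: 10 vinyl epoxy ester (C2=C3 vinyl group)
Conditions: RhCl(PPh3)3 (2.5 mol%), PPh3, TMSCHN2, i-PrOH, THF, rt
Reagents that add atoms: trimethylsilyldiazomethane, C[Si](C)(C)C=[N+]=[N-]
Why: The rhodium-catalysed Lebel methylenation generates Ph3P=CH2 under neutral, salt-free conditions, so the α-stereogenic, β,γ-unsaturated aldehyde should be olefinated without epimerisation at C1 or migration of the olefin, and the glycidic ester is inert.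

Step 8
Reactants: 10 vinyl epoxy ester
Product: 11 vinyl epoxy alcohol (C11 primary alcohol)
Conditions: i-Bu2AlH, CH2Cl2, −78 °C; aq. potassium sodium tartrate
Reagents that add atoms: none
Why: Hydride reduction of the glycidic ester to the primary alcohol at −78 °C is a standard route to 2,3-epoxy alcohols, and at this temperature the oxirane is not opened.

Step 9
Reactants: 11 vinyl epoxy alcohol
Product: 13 morpholine amide (C11–C10H2–C9(=O)–morpholine), via epoxy triflate 12 (not isolated)
Conditions: Tf2O, 2,6-lutidine, CH2Cl2, −78 °C; then the lithium enolate of 4-acetylmorpholine [from 4-acetylmorpholine, LiN(i-Pr)2], THF/DMPU, −78 → −20 °C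
Reagents that add atoms: 4-acetylmorpholine, CC(=O)N1CCOCC1
Why: The triflate, which has no β-hydrogen and cannot eliminate, is displaced by the small, strongly nucleophilic amide enolate (SN2 alkylation of an amide enolate) to install C10 and C9, while the trisubstituted oxirane is a far poorer electrophile at these temperatures.

Step 10
Reactants: 13 morpholine amide
Product: 15 C3 primary alcohol, via alkyl catecholboronate 14 (not isolated)
Conditions: catecholborane, RhCl(PPh3)3 (2 mol%), THF, 0 °C; then 30% H2O2, aq. NaOH, 0 °C
Reagents that add atoms: hydrogen peroxide, OO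
Why: Rhodium-catalysed hydroboration with catecholborane is selective for the monosubstituted vinyl group over the hindered 1,1-disubstituted olefin and does not reduce the amide, and oxidation of the anti-Markovnikov boronate gives the C3 alcohol.

Step 11
Reactants: 15 C3 primary alcohol
Product: 16 C3 primary iodide
Conditions: I2, PPh3, imidazole, CH2Cl2, 0 °C
Reagents that add atoms: iodine, II
Why: Appel-type iodination converts the unhindered primary alcohol into the iodide under buffered conditions that leave the oxirane, amide and silyl ether intact.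

Step 12
Reactants: 17 (R)-lactic acid
Product: 18 (2R,5R)-2-tert-butyl-5-methyl-1,3-dioxolan-4-one
Conditions: pivalaldehyde, p-TsOH (cat.), pentane, reflux (Dean–Stark); recrystallisation of the cis isomer
Reagents that add atoms: pivalaldehyde, CC(C)(C)C=O
Why: Acid-catalysed acetalisation under thermodynamic control favours the cis-dioxolanone, which is purified by crystallisation and stores the lactate chirality in the acetal centre (Seebach self-regeneration of stereocentres).

Step 13
Reactants: 16 C3 primary iodide + 18 (2R,5R)-2-tert-butyl-5-methyl-1,3-dioxolan-4-one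
Product: 20 (2R,5S)-5-alkyl-2-tert-butyl-5-methyl-1,3-dioxolan-4-one (C3–C4 bond formed), via lithium enolate 19 (not isolated)
Conditions: 18 (2.5 equiv), LiN(i-Pr)2, THF, −78 °C; then 16, DMPU, −78 → −30 °C
Reagents that add atoms: none
Why: Alkylation of the lactate-derived dioxolanone enolate by the unbranched primary iodide occurs on the face anti to the tert-butyl group, so the C3 chain takes the place of the former lactate hydrogen and C4 is set with the S configuration of the target, as in known alkylations of this enolate with simple alkyl iodides.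

Step 14
Reactants: 20 alkylated dioxolanone
Product: 21 α-hydroxy acid (C4–OH and C5 acid)
Conditions: LiOH, THF/H2O, 0 °C → rt; then aq. NaH2PO4 (pH 4)
Reagents that add atoms: lithium hydroxide, [Li+].[OH-]
Why: Hydroxide opens the acylal-type lactone and releases pivalaldehyde, the fully substituted C4 cannot epimerise, and the morpholine amide resists LiOH at room temperature.

Step 15
Reactants: 21 α-hydroxy acid
Product: 23 C4 triethylsilyl ether acid, via bis(triethylsilyl) ester ether 22 (not isolated)
Conditions: Et3SiOTf (3 equiv), 2,6-lutidine, CH2Cl2, −78 °C; then K2CO3, MeOH/H2O, 0 °C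
Reagents that add atoms: triethylsilyl triflate, CC[Si](CC)(CC)OS(=O)(=O)C(F)(F)F
Why: The silyl triflate silylates the tertiary alcohol and, transiently, the acid at a temperature that spares the oxirane, and the labile silyl ester is then cleaved selectively by mild basic methanolysis while the tertiary silyl ether stays.

Step 16
Reactants: 23 C4 triethylsilyl ether acid
Product: 24 isopropenyl ketone acid (C9 ketone)
Conditions: CH2=C(Me)MgBr (4 equiv), THF, 0 °C; aq. NH4Cl, then pH 4 buffer
Reagents that add atoms: isopropenylmagnesium bromide, C=C(C)[Mg]Br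
Why: Morpholine amides acylate Grignard reagents once through a stable tetrahedral magnesium adduct (Weinreb-type ketone synthesis), and the carboxylate formed by the first equivalent is inert, so only C9 is attacked and C8, C7 and the C8 methyl are added.

Step 17
Reactants: 24 isopropenyl ketone acid
Product: 25 seco hydroxy acid (C9 epimers)
Conditions: NaBH4, CeCl3·7H2O, MeOH, −40 °C
Reagents that add atoms: none
Why: Luche reduction gives clean 1,2-reduction of the α-methylene ketone to the allylic alcohol without conjugate reduction, and the C9 epimer mixture is accepted because this centre is consumed later.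

Step 18
Reactants: 25 seco hydroxy acid
Product: 27 12-membered lactone (C9–O–C5 ester; C9 epimers), via mixed anhydride 26 (not isolated)
Conditions: 2,4,6-Cl3C6H2COCl, Et3N, THF, rt; then slow addition to DMAP, PhMe, 80 °C (1 mM)
Reagents that add atoms: none
Why: Yamaguchi macrolactonisation activates the α-oxygenated acid as the mixed anhydride and, under high dilution with DMAP, should close the 12-membered ring through the C9 alcohol, which is a C–O closure and far easier than a macrocyclic C–C bond formation.

Step 19
Reactants: 27 12-membered lactone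
Product: 28 12-membered 2-methylene oxacycle (C5=C6H2 enol ether; C9 isopropenyl)
Conditions: Cp2TiMe2 (3 equiv), PhMe, 65 °C, dark; filtration through basic Al2O3
Reagents that add atoms: dimethyltitanocene, [CH3-].[CH3-].[Ti+4].c1cc[cH-]c1.c1cc[cH-]c1
Why: Petasis methylenation: thermally generated Cp2Ti=CH2 adds to the lactone carbonyl, which is hindered but activated by its α-oxygen, and cycloreversion of the oxatitanacyclobutane gives the enol ether under non-Lewis-acidic conditions that spare the oxirane and both silyl ethers.

Step 20
Reactants: 28 12-membered 2-methylene oxacycle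
Product: 29 bis-silyl 14-membered ketone (E-C8=C9)
Conditions: PhMe, i-Pr2NEt (trace), base-washed glass, 130 °C, sealed tube
Reagents that add atoms: none
Why: Heating the allyl vinyl ether unit C6=C5–O–C9–C8=C7 of 28 triggers a concerted, suprafacial [3,3]-sigmatropic (Claisen) rearrangement in which C6–C7 forms while O–C9 breaks, giving the C5 ketone and the C8=C9 olefin. The closest known reaction type is the thermal Claisen ring expansion of 2-methylene oxacycles bearing an alkenyl group next to the ring oxygen, made by titanium methylenation of alkenyl lactones and applied here to a 12-membered ring. The 14-membered carbocycle does not arise by end-to-end closure but by ring expansion: the ring oxygen is excised and C6, C7 and C8 are inserted through a six-membered chair-like transition state spanned by the macrocycle. No new stereocentre is formed; C9 becomes sp2, so both C9 epimers should converge, and C1, C4, C12 and C13 are spectators. The step needs E selectivity at C8=C9, which the substrate secures because the chair with C10 equatorial avoids the clash between an axial C10 and the fully substituted C4 on the enol ether carbon C5. Neutral, acid-free conditions keep the enol ether, the oxirane and both silyl ethers intact until the ketone has formed.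

Step 21
Reactants: 29 bis-silyl 14-membered ketone
Product: 30 diol (C16 allylic alcohol and C4 tertiary alcohol)
Conditions: HF·pyridine, pyridine, THF, 0 °C → rt
Reagents that add atoms: none
Why: Pyridine-buffered HF removes the primary tert-butyldimethylsilyl and the tertiary triethylsilyl ether in one operation, mildly enough to spare the trisubstituted oxirane and without the base that could trigger an α-ketol shift.

Step 22
Reactants: 30 diol
Product: 31 enal (C16 aldehyde)
Conditions: MnO2, CH2Cl2, rt
Reagents that add atoms: none
Why: MnO2 oxidises only the allylic primary alcohol to the 2-substituted acrolein and leaves the tertiary alcohol, ketone, oxirane and trisubstituted olefin alone.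

Step 23
Reactants: 31 enal
Product: 32 acrylic acid (C16 acid)
Conditions: NaClO2, NaH2PO4, 2-methyl-2-butene, t-BuOH/H2O, 0 °C
Reagents that add atoms: sodium chlorite, [Na+].[O-]Cl=O
Why: Pinnick oxidation converts the α,β-unsaturated aldehyde into the acid, and the alkene scavenger removes HOCl before it can reach the C8=C9 olefin.

Step 24
Reactants: 32 acrylic acid
Product: 33 CNP0154954.4 (target)
Conditions: TMSCHN2, PhMe/MeOH, 0 °C
Reagents that add atoms: trimethylsilyldiazomethane, C[Si](C)(C)C=[N+]=[N-]
Why: Esterification with trimethylsilyldiazomethane methylates the carboxylic acid quantitatively under neutral conditions, leaving the tertiary alcohol, ketone and oxirane untouched, and gives the target.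

**Compound list**

1 | (R)-carvone | CC1=CC[C@H](CC1=O)C(C)=C | starting material
2 | (R)-10-chlorocarvone | CC1=CC[C@H](CC1=O)C(=C)CCl | intermediate
3 | (R)-10-acetoxycarvone | CC1=CC[C@H](CC1=O)C(=C)COC(C)=O | intermediate (not isolated)
4 | (R)-10-hydroxycarvone | CC1=CC[C@H](CC1=O)C(=C)CO | intermediate
5 | (R)-10-(tert-butyldimethylsilyloxy)carvone | CC1=CC[C@H](CC1=O)C(=C)CO[Si](C)(C)C(C)(C)C | intermediate
6 | (1R,4R,6R)-4-[3-(tert-butyldimethylsilyloxy)prop-1-en-2-yl]-1-methyl-7-oxabicyclo[4.1.0]heptan-2-one (oxirane trans to the side chain) | C=C(CO[Si](C)(C)C(C)(C)C)[C@H]1CC(=O)[C@]2(C)O[C@@H]2C1 | intermediate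
7 | potassium C2 enolate of 6 | C=C(CO[Si](C)(C)C(C)(C)C)[C@H]1C=C([O-])[C@]2(C)O[C@@H]2C1.[K+] | intermediate (not isolated)
8 | C2-hydroxy derivative of 6 (α-ketol, C2 epimers) | C=C(CO[Si](C)(C)C(C)(C)C)[C@H]1C(O)C(=O)[C@]2(C)O[C@@H]2C1 | intermediate
9 | seco ester aldehyde: methyl 2-methyloxirane-2-carboxylate (C11/C12) whose C13 carries CH2–C1H(CHO)–C(=CH2)CH2OTBS | C=C(CO[Si](C)(C)C(C)(C)C)[C@@H](C=O)C[C@H]1O[C@@]1(C)C(=O)OC | intermediate
10 | vinyl epoxy ester (C2=C3 vinyl on C1) | C=C(CO[Si](C)(C)C(C)(C)C)[C@@H](C=C)C[C@H]1O[C@@]1(C)C(=O)OC | intermediate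
11 | vinyl epoxy alcohol (C11H2OH) | C=C(CO[Si](C)(C)C(C)(C)C)[C@@H](C=C)C[C@H]1O[C@@]1(C)CO | intermediate
12 | epoxy triflate (C11H2OTf) | C=C(CO[Si](C)(C)C(C)(C)C)[C@@H](C=C)C[C@H]1O[C@@]1(C)COS(=O)(=O)C(F)(F)F | intermediate (not isolated)
13 | morpholine amide (C9 amide, C10 and C11 methylenes) | C=C(CO[Si](C)(C)C(C)(C)C)[C@@H](C=C)C[C@H]1O[C@@]1(C)CCC(=O)N2CCOCC2 | intermediate
14 | C3 alkyl catecholboronate of 13 | C=C(CO[Si](C)(C)C(C)(C)C)[C@@H](CCB1Oc2ccccc2O1)C[C@H]3O[C@@]3(C)CCC(=O)N4CCOCC4 | intermediate (not isolated)
15 | C3 primary alcohol | C=C(CO[Si](C)(C)C(C)(C)C)[C@@H](CCO)C[C@H]1O[C@@]1(C)CCC(=O)N2CCOCC2 | intermediate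
16 | C3 primary iodide | C=C(CO[Si](C)(C)C(C)(C)C)[C@@H](CCI)C[C@H]1O[C@@]1(C)CCC(=O)N2CCOCC2 | intermediate
17 | (R)-lactic acid | C[C@@H](O)C(=O)O | starting material
18 | (2R,5R)-2-tert-butyl-5-methyl-1,3-dioxolan-4-one (cis) | C[C@H]1O[C@@H](C(C)(C)C)OC1=O | intermediate
19 | lithium enolate of 18 | CC1=C([O-])O[C@H](C(C)(C)C)O1.[Li+] | intermediate (not isolated)
20 | (2R,5S)-5-alkyl-2-tert-butyl-5-methyl-1,3-dioxolan-4-one (alkyl = C3 chain of 16; methyl cis to tert-butyl) | C=C(CO[Si](C)(C)C(C)(C)C)[C@@H](CC[C@]1(C)O[C@@H](C(C)(C)C)OC1=O)C[C@H]2O[C@@]2(C)CCC(=O)N3CCOCC3 | intermediate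
21 | (4S)-α-hydroxy acid (C4–OH, C5 acid) | C=C(CO[Si](C)(C)C(C)(C)C)[C@@H](CC[C@](C)(O)C(=O)O)C[C@H]1O[C@@]1(C)CCC(=O)N2CCOCC2 | intermediate
22 | bis(triethylsilyl) ester ether of 21 | C=C(CO[Si](C)(C)C(C)(C)C)[C@@H](CC[C@](C)(O[Si](CC)(CC)CC)C(=O)O[Si](CC)(CC)CC)C[C@H]1O[C@@]1(C)CCC(=O)N2CCOCC2 | intermediate (not isolated)
23 | C4 triethylsilyl ether acid | C=C(CO[Si](C)(C)C(C)(C)C)[C@@H](CC[C@](C)(O[Si](CC)(CC)CC)C(=O)O)C[C@H]1O[C@@]1(C)CCC(=O)N2CCOCC2 | intermediate
24 | isopropenyl ketone acid (C9 ketone) | C=C(CO[Si](C)(C)C(C)(C)C)[C@@H](CC[C@](C)(O[Si](CC)(CC)CC)C(=O)O)C[C@H]1O[C@@]1(C)CCC(=O)C(C)=C | intermediate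
25 | seco hydroxy acid (C9 carbinol, epimer mixture) | C=C(CO[Si](C)(C)C(C)(C)C)[C@@H](CC[C@](C)(O[Si](CC)(CC)CC)C(=O)O)C[C@H]1O[C@@]1(C)CCC(O)C(C)=C | intermediate
26 | mixed 2,4,6-trichlorobenzoic anhydride of 25 | C=C(CO[Si](C)(C)C(C)(C)C)[C@@H](CC[C@](C)(O[Si](CC)(CC)CC)C(=O)OC(=O)c1c(Cl)cc(Cl)cc1Cl)C[C@H]2O[C@@]2(C)CCC(O)C(C)=C | intermediate (not isolated)
27 | 12-membered lactone (C9 epimer mixture) | C=C(CO[Si](C)(C)C(C)(C)C)[C@H]1CC[C@](C)(O[Si](CC)(CC)CC)C(=O)OC(C(C)=C)CC[C@]2(C)O[C@@H]2C1 | intermediate
28 | 12-membered 2-methylene oxacycle, precursor of the key step (C9 epimer mixture) | C=C(CO[Si](C)(C)C(C)(C)C)[C@H]1CC[C@](C)(O[Si](CC)(CC)CC)C(=C)OC(C(C)=C)CC[C@]2(C)O[C@@H]2C1 | intermediate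
29 | bis-silyl 14-membered ketone with E-C8=C9, product of the key step | C=C(CO[Si](C)(C)C(C)(C)C)[C@H]1CC[C@](C)(O[Si](CC)(CC)CC)C(=O)CC/C(C)=C/CC[C@]2(C)O[C@@H]2C1 | intermediate
30 | diol (C16–OH, C4–OH) | C=C(CO)[C@H]1CC[C@](C)(O)C(=O)CC/C(C)=C/CC[C@]2(C)O[C@@H]2C1 | intermediate
31 | enal (C16 aldehyde) | C=C(C=O)[C@H]1CC[C@](C)(O)C(=O)CC/C(C)=C/CC[C@]2(C)O[C@@H]2C1 | intermediate
32 | acrylic acid (C16 acid) | C=C(C(=O)O)[C@H]1CC[C@](C)(O)C(=O)CC/C(C)=C/CC[C@]2(C)O[C@@H]2C1 | intermediate
33 | CNP0154954.4: methyl 2-[(1S,4S,8E,12S,13R)-12,13-epoxy-4-hydroxy-4,8,12-trimethyl-5-oxocyclotetradec-8-en-1-yl]acrylate (target locants) | C=C(C(=O)OC)[C@H]1CC[C@](C)(O)C(=O)CC/C(C)=C/CC[C@]2(C)O[C@@H]2C1 | target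

**Step count**

Total: 24 steps. Longest linear sequence: 23 steps from (R)-carvone (steps 1–11 and 13–24); step 12 is the one-step side branch from (R)-lactic acid.

**Steps most likely to fail**

1. Step 20 (key rearrangement). One C9 epimer of 28 may be forced through a boat-like or axial-C10 transition state, which would erode the E selectivity. It may also react so slowly that ionisation of the allylic C9–O bond or hydrolysis of the enol ether competes during prolonged heating. Fallback (supply a single C9 epimer by stereoconvergent relactonisation; written for the case that the 9S epimer is the poor one, with the roles exchanged otherwise): it sets out from lactone 27, whose epimers are separated by chromatography. The (9S)-lactone F1 is saponified (LiOH, THF/MeOH/H2O, 50 °C) to the (9S)-seco acid F2. F2 is closed with inversion at C9 by Mitsunobu lactonisation (PPh3, DIAD, PhMe, high dilution) to the (9R)-lactone F3, the same epimer that the separation gives directly. Cp2TiMe2 methylenation then gives the (9R)-enol ether F4, and its thermolysis comes back to the route at 29.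

2. Step 9 (substitution at C11). Displacement at the carbon flanked by the fully substituted oxirane carbon may be slower than decomposition of the kinetic amide enolate or of the triflate at the temperatures both tolerate. Fallback (a stabilised carbanion that can be heated, then reductive removal of the activating group): it sets out from alcohol 11, which is iodinated (I2, PPh3, imidazole, CH2Cl2) to the epoxy iodide F5. The sodium salt of 4-[(phenylsulfonyl)acetyl]morpholine (NaH, DMF, 50 °C) is alkylated by F5 to the α-sulfonyl amide F6. Reductive desulfonylation (SmI2, THF/MeOH, −78 °C) comes back to the route at 13.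

3. Step 18 (macrolactonisation). Because the acyl carbon C5 is shielded by the fully substituted C4, DMAP may attack the aryl carbonyl of the mixed anhydride instead, transferring the trichlorobenzoyl group to the C9 alcohol, and intermolecular esterification may outrun closure of the 12-membered ring. Fallback (activate the alcohol instead of the acid): Mitsunobu macrolactonisation (PPh3, DIAD, PhMe, slow addition, rt) sets out from 25 and comes back to the route at 27. The carboxylate acts as the nucleophile, and the inversion at C9 is of no consequence. This fallback makes no compound outside the list (F0).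

**Further compounds**

F1 | step 20 | (9S)-epimer of lactone 27 | C=C(CO[Si](C)(C)C(C)(C)C)[C@H]1CC[C@](C)(O[Si](CC)(CC)CC)C(=O)O[C@H](C(C)=C)CC[C@]2(C)O[C@@H]2C1
F2 | step 20 | (9S)-epimer of seco hydroxy acid 25 | C=C(CO[Si](C)(C)C(C)(C)C)[C@@H](CC[C@](C)(O[Si](CC)(CC)CC)C(=O)O)C[C@H]1O[C@@]1(C)CC[C@H](O)C(C)=C
F3 | step 20 | (9R)-epimer of lactone 27 | C=C(CO[Si](C)(C)C(C)(C)C)[C@H]1CC[C@](C)(O[Si](CC)(CC)CC)C(=O)O[C@@H](C(C)=C)CC[C@]2(C)O[C@@H]2C1
F4 | step 20 | (9R)-epimer of enol ether 28 | C=C(CO[Si](C)(C)C(C)(C)C)[C@H]1CC[C@](C)(O[Si](CC)(CC)CC)C(=C)O[C@@H](C(C)=C)CC[C@]2(C)O[C@@H]2C1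
F5 | step 9 | epoxy iodide (C11H2I analogue of 11) | C=C(CO[Si](C)(C)C(C)(C)C)[C@@H](C=C)C[C@H]1O[C@@]1(C)CI
F6 | step 9 | C10-phenylsulfonyl derivative of amide 13 (C10 epimers) | C=C(CO[Si](C)(C)C(C)(C)C)[C@@H](C=C)C[C@H]1O[C@@]1(C)CC(C(=O)N2CCOCC2)S(=O)(=O)c3ccccc3
F0 | step 18 | none | none
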